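**Retrosynthetic overview**

1. The last C–C bond joins the two halves: the alkyllithium from iodide 30 adds to vinylogous ester 12, then acid triggers the 1,3-carbonyl transposition and removes all silyl groups.
2. Hydroazulenone 12 comes from a dichloroketene [2+2] cycloaddition on the silyl enol ether of diquinane ketone 6, followed by retro-aldol ring expansion to the cycloheptane-1,3-dione. Ketone 6 comes from a first dichloroketene [2+2] on cyclopentenyl silyl ether 3 (from (R)-linalool by ring-closing metathesis), diazomethane ring expansion and reductive gem-dimethylation.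
3. Benzoxepane 30 comes from reductive opening of bicyclic ketal 27. Its cyclohexanone precursor 26 comes from enone 22 (from (S)-linalool) by hydroxyl-directed vinyl conjugate addition and enolate alkylation with iodide 16 (from (S)-α-hydroxy-γ-butyrolactone).
4. Ring order: cyclopentene (metathesis) → cyclobutanone → cyclopentanone → cycloheptanedione; separately cyclohexene (metathesis) → oxepane; the halves are united last.

Assumption: (R)-(−)-linalool, (S)-(+)-linalool and (S)-α-hydroxy-γ-butyrolactone are taken as commercial chiral-pool materials of high enantiomeric purity; every other reagent and catalyst is achiral.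

**Hydroazulenone half (from (R)-linalool)**

Step 1
Reactants: 1 (R)-(−)-linalool
Product: 2 (R)-1-methylcyclopent-2-en-1-ol
Conditions: second-generation Grubbs catalyst (H2IMes)(PCy3)Cl2Ru=CHPh (0.5 mol %), CH2Cl2, 40 °C
Reagents that add atoms: none
Why: Ring-closing metathesis between the vinyl group and the trisubstituted alkene expels 2-methylpropene and leaves the bought carbinol stereocentre untouched.

Step 2
Reactants: 2 (R)-1-methylcyclopent-2-en-1-ol
Product: 3 (R)-tert-butyldimethyl[(1-methylcyclopent-2-en-1-yl)oxy]silane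
Conditions: TBSOTf, 2,6-lutidine, CH2Cl2, 0 °C
Reagents that add atoms: tert-butyldimethylsilyl trifluoromethanesulfonate, CC(C)(C)[Si](C)(C)OS(=O)(=O)C(F)(F)F
Why: O-Silylation protects the tertiary alcohol and makes the oxygen-bearing face of the ring the more hindered one for the cycloaddition.

Step 3
Reactants: 3 (R)-tert-butyldimethyl[(1-methylcyclopent-2-en-1-yl)oxy]silane
Product: 4 (1R,2R,5R)-6,6-dichloro-2-methyl-2-(tert-butyldimethylsilyloxy)bicyclo[3.2.0]heptan-7-one
Conditions: Cl3CCOCl, Zn(Cu), DME, Et2O, 25 °C, slow addition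
Reagents that add atoms: trichloroacetyl chloride, ClC(Cl)(Cl)C(Cl)=O
Why: The [2+2] ketene–alkene cycloaddition is suprafacial on the alkene (cis ring fusion), is expected to occur anti to the silyloxy group (on the methyl face) so that both ring-fusion centres follow from the bought one, and puts the CCl2 terminus on the alkene carbon remote from the quaternary carbinol.

Step 4
Reactants: 4 (1R,2R,5R)-6,6-dichloro-2-methyl-2-(tert-butyldimethylsilyloxy)bicyclo[3.2.0]heptan-7-one
Product: 5 (1R,5R,6R)-2,2-dichloro-6-methyl-6-(tert-butyldimethylsilyloxy)bicyclo[3.3.0]octan-3-one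
Conditions: CH2N2, Et2O, MeOH (cat.), 0 °C
Reagents that add atoms: diazomethane, C=[N+]=[N-]
Why: In this diazomethane ring expansion only the non-chlorinated α-carbon migrates, so the CH2 group enters between the carbonyl and the ring-fusion carbon next to the carbinol.

Step 5
Reactants: 5 (1R,5R,6R)-2,2-dichloro-6-methyl-6-(tert-butyldimethylsilyloxy)bicyclo[3.3.0]octan-3-one
Product: 6 (1R,5R,6R)-6-(tert-butyldimethylsilyloxy)-2,2,6-trimethylbicyclo[3.3.0]octan-3-one
Conditions: Me2CuLi (4 equiv), Et2O, −78 to −40 °C; then MeI, HMPA, −40 °C to rt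
Reagents that add atoms: iodomethane, CI
Why: Reductive alkylation of the α,α-dichloro ketone: the cuprate removes each chlorine to give an enolate fixed at that carbon, which MeI methylates, so the gem-dimethyl group is placed without an enolate regiochemistry problem.

Step 6
Reactants: 6 (1R,5R,6R)-6-(tert-butyldimethylsilyloxy)-2,2,6-trimethylbicyclo[3.3.0]octan-3-one
Product: 7 (1R,5S,6R)-6-(tert-butyldimethylsilyloxy)-2,2,6-trimethyl-3-(trimethylsilyloxy)bicyclo[3.3.0]oct-3-ene
Conditions: TMSOTf, Et3N, CH2Cl2, 0 °C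
Reagents that add atoms: trimethylsilyl trifluoromethanesulfonate, C[Si](C)(C)OS(=O)(=O)C(F)(F)F
Why: Soft enolisation and O-silylation give a single silyl enol ether because only one α-CH2 remains.

Step 7
Reactants: 7 (1R,5S,6R)-6-(tert-butyldimethylsilyloxy)-2,2,6-trimethyl-3-(trimethylsilyloxy)bicyclo[3.3.0]oct-3-ene
Product: 8 dichlorocyclobutanone adduct of 7 (cyclobutanone fused across C3–C4; CCl2 on the siloxy carbon C3 and C=O on C4)
Conditions: Cl2CHCOCl, Et3N, hexane, rt
Reagents that add atoms: dichloroacetyl chloride, ClC(Cl)C(Cl)=O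
Why: The [2+2] cycloaddition of dichloroketene to the silyl enol ether (ketene carbonyl carbon to the nucleophilic β-carbon) sets up the fragmentation that forms the seven-membered ring; its new stereocentres are lost in step 8.

Step 8
Reactants: 8 dichlorocyclobutanone adduct of 7
Product: 10 (1R,7R,8R)-8-(tert-butyldimethylsilyloxy)-2,2,8-trimethylbicyclo[5.3.0]decane-3,5-dione, via dechlorinated siloxycyclobutanone 9 (not isolated)
Conditions: Zn dust, AcOH, i-PrOH/H2O, 0 °C to rt; then 80 °C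
Reagents that add atoms: none
Why: Zinc dechlorination followed by desilylative retro-aldol cleavage of the ring-fusion bond is a two-carbon ring expansion to the cycloheptane-1,3-dione and does not touch the three stereocentres.

Step 9
Reactants: 10 (1R,7R,8R)-8-(tert-butyldimethylsilyloxy)-2,2,8-trimethylbicyclo[5.3.0]decane-3,5-dione
Product: 11 (1R,7R,8R)-8-(tert-butyldimethylsilyloxy)-2,2,4,8-tetramethylbicyclo[5.3.0]decane-3,5-dione (C4 epimers and enol)
Conditions: MeI, K2CO3, acetone, 56 °C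
Reagents that add atoms: iodomethane, CI
Why: C-Alkylation of the 1,3-dione enolate occurs at the doubly activated carbon between the carbonyls.

Step 10
Reactants: 11 (1R,7R,8R)-8-(tert-butyldimethylsilyloxy)-2,2,4,8-tetramethylbicyclo[5.3.0]decane-3,5-dione
Product: 12 (1R,7R,8R)-8-(tert-butyldimethylsilyloxy)-5-methoxy-2,2,4,8-tetramethylbicyclo[5.3.0]dec-4-en-3-one
Conditions: HC(OMe)3, MeOH, TsOH·H2O (cat.), rt
Reagents that add atoms: trimethyl orthoformate, COC(OC)OC
Why: Acid-catalysed enol ether formation takes place at the less hindered carbonyl, leaving the ketone beside the gem-dimethyl carbon free as the vinylogous ester needed for a Stork–Danheiser transposition.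

**Side-chain electrophile (from (S)-α-hydroxy-γ-butyrolactone)**

Step 11
Reactants: 13 (S)-α-hydroxy-γ-butyrolactone
Product: 14 (3S)-4-methylpentane-1,3,4-triol
Conditions: MeMgBr (3.5 equiv), THF, 0 °C to rt
Reagents that add atoms: methylmagnesium bromide, C[Mg]Br
Why: Double Grignard addition to the lactone carbonyl gives the tertiary alcohol, while the α-carbon, carrying an alkoxide, is not enolised and keeps its configuration.

Step 12
Reactants: 14 (3S)-4-methylpentane-1,3,4-triol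
Product: 15 2-[(4S)-2,2,5,5-tetramethyl-1,3-dioxolan-4-yl]ethan-1-ol
Conditions: Me2C(OMe)2, PPTS (cat.), acetone, rt
Reagents that add atoms: 2,2-dimethoxypropane, COC(C)(C)OC
Why: Thermodynamic acetonide formation selects the vicinal diol (five-membered dioxolane) and leaves the primary alcohol free.

Step 13
Reactants: 15 2-[(4S)-2,2,5,5-tetramethyl-1,3-dioxolan-4-yl]ethan-1-ol
Product: 16 (4S)-4-(2-iodoethyl)-2,2,5,5-tetramethyl-1,3-dioxolane
Conditions: I2, PPh3, imidazole, CH2Cl2, 0 °C to rt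
Reagents that add atoms: iodine, II
Why: Appel-type iodination converts the primary alcohol into the iodide without touching the stereocentre.

**Benzoxepane half (from (S)-linalool)**

Step 14
Reactants: 17 (S)-(+)-linalool
Product: 19 (5S)-5-ethenyl-5-methyloxolan-2-ol (lactol, anomer mixture), via ozonide 18 (not isolated)
Conditions: O3 (1 equiv), CH2Cl2, −78 °C; then Me2S, −78 °C to rt
Reagents that add atoms: ozone, [O-][O+]=O
Why: Ozonolysis selects the electron-rich trisubstituted alkene over the vinyl group, and the resulting hydroxy aldehyde closes to the lactol.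

Step 15
Reactants: 19 (5S)-5-ethenyl-5-methyloxolan-2-ol
Product: 20 (6S)-2,6-dimethylocta-1,7-diene-3,6-diol (C3 epimers)
Conditions: isopropenylMgBr (3 equiv), THF, 0 °C to rt
Reagents that add atoms: isopropenylmagnesium bromide, CC(=C)[Mg]Br
Why: Grignard addition to the open hydroxy-aldehyde form of the lactol gives the diene; the new carbinol centre is removed in step 17.

Step 16
Reactants: 20 (6S)-2,6-dimethylocta-1,7-diene-3,6-diol
Product: 21 (4S)-2,4-dimethylcyclohex-2-ene-1,4-diol (C1 epimers)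
Conditions: second-generation Grubbs catalyst (H2IMes)(PCy3)Cl2Ru=CHPh (2 mol %), CH2Cl2, 40 °C
Reagents that add atoms: none
Why: Ring-closing metathesis of the vinyl and isopropenyl groups forms the trisubstituted cyclohexene and releases ethene.

Step 17
Reactants: 21 (4S)-2,4-dimethylcyclohex-2-ene-1,4-diol
Product: 22 (4S)-4-hydroxy-2,4-dimethylcyclohex-2-en-1-one
Conditions: MnO2 (excess), CH2Cl2, rt
Reagents that add atoms: none
Why: Allylic oxidation with MnO2 converts only the secondary allylic alcohol, and both C1 epimers converge on one enone.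

Step 18
Reactants: 22 (4S)-4-hydroxy-2,4-dimethylcyclohex-2-en-1-one
Product: 24 (3R,4S)-3-ethenyl-2,4-dimethyl-1,4-bis(triethylsilyloxy)cyclohex-1-ene, via magnesium enolate 23 (not isolated)
Conditions: vinylMgBr (3.5 equiv), THF, −78 to −20 °C; then TESCl, HMPA, −78 °C to rt
Reagents that add atoms: vinylmagnesium bromide, C=C[Mg]Br; chlorotriethylsilane, CC[Si](Cl)(CC)CC
Why: Alkoxide-directed conjugate addition delivers the vinyl group to C3 on the face of the C4 oxygen (cis), and silylation traps the enolate at the position needed for the next step.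

Step 19
Reactants: 24 (3R,4S)-3-ethenyl-2,4-dimethyl-1,4-bis(triethylsilyloxy)cyclohex-1-ene; 16 (4S)-4-(2-iodoethyl)-2,2,5,5-tetramethyl-1,3-dioxolane
Product: 26 (2R,3R,4S)-3-ethenyl-2,4-dimethyl-2-{2-[(4S)-2,2,5,5-tetramethyl-1,3-dioxolan-4-yl]ethyl}-4-(triethylsilyloxy)cyclohexan-1-one, via lithium enolate 25 (not isolated)
Conditions: MeLi (1.05 equiv), THF, 0 °C to rt; then 16, DMPU, −40 °C to rt
Reagents that add atoms: none
Why: MeLi unmasks the enolate and SN2 alkylation is expected to occur trans to the adjacent vinyl group, which sets the quaternary centre with methyl cis to vinyl.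

Step 20
Reactants: 26 (2R,3R,4S)-3-ethenyl-2,4-dimethyl-2-{2-[(4S)-2,2,5,5-tetramethyl-1,3-dioxolan-4-yl]ethyl}-4-(triethylsilyloxy)cyclohexan-1-one
Product: 27 tricyclic ketal (C1 of the cyclohexane is the ketal carbon of a 6,8-dioxabicyclo[3.2.1]octane formed with the side-chain secondary and tertiary oxygens; vinyl and triethylsilyl ether retained)
Conditions: CSA (10 mol %), CH2Cl2, rt
Reagents that add atoms: none
Why: Acid-catalysed transketalisation moves the diol from acetone onto the ring ketone, forming both C–O bonds of the future oxepane under thermodynamic control.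

Step 21
Reactants: 27 tricyclic ketal
Product: 28 (3S,5aR,6R,7S,9aR)-6-ethenyl-2,2,5a,7-tetramethyl-3,7-bis(triethylsilyloxy)decahydro-1-benzoxepine
Conditions: Et3SiH (5 equiv), TESOTf (1.1 equiv), CH2Cl2, −78 to −40 °C; Et3N quench
Reagents that add atoms: triethylsilyl trifluoromethanesulfonate, CC[Si](CC)(CC)OS(=O)(=O)C(F)(F)F; triethylsilane, CC[SiH](CC)CC
Why: In this silyl triflate-promoted reductive ketal opening (ionic hydrogenation) the less hindered secondary ketal oxygen is silylated and leaves, and hydride adds axially anti to the angular methyl, giving the trans-fused oxepane with C3 already fixed by the chiral pool.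

Step 22
Reactants: 28 (3S,5aR,6R,7S,9aR)-6-ethenyl-2,2,5a,7-tetramethyl-3,7-bis(triethylsilyloxy)decahydro-1-benzoxepine
Product: 30 (3S,5aR,6R,7S,9aR)-6-(2-iodoethyl)-2,2,5a,7-tetramethyl-3,7-bis(triethylsilyloxy)decahydro-1-benzoxepine, via alkylzirconocene chloride 29 (not isolated)
Conditions: Cp2Zr(H)Cl (1.5 equiv), THF, rt; then I2, 0 °C
Reagents that add atoms: iodine, II
Why: Hydrozirconation places zirconium on the terminal carbon of the vinyl group and iodinolysis gives the primary iodide.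

**Union**

Step 23
Reactants: 30 (3S,5aR,6R,7S,9aR)-6-(2-iodoethyl)-2,2,5a,7-tetramethyl-3,7-bis(triethylsilyloxy)decahydro-1-benzoxepine; 12 (1R,7R,8R)-8-(tert-butyldimethylsilyloxy)-5-methoxy-2,2,4,8-tetramethylbicyclo[5.3.0]dec-4-en-3-one
Product: 33 target (CNP0397160.2): (1R,7R,8R)-3-{2-[(3S,5aR,6R,7S,9aR)-3,7-dihydroxy-2,2,5a,7-tetramethyldecahydro-1-benzoxepin-6-yl]ethyl}-8-hydroxy-2,2,4,8-tetramethylbicyclo[5.3.0]dec-3-en-5-one, via alkyllithium 31 (not isolated), via lithium alkoxide adduct 32 (not isolated)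
Conditions: t-BuLi (2.1 equiv), Et2O/pentane, −78 °C; then 12, THF, −78 to 0 °C; then 48% aq HF, MeCN, rt
Reagents that add atoms: none
Why: Iodine–lithium exchange and 1,2-addition to the vinylogous ester are followed by the acid-triggered Stork–Danheiser 1,3-carbonyl transposition to the tetrasubstituted enone and loss of all three silyl ethers, with no stereocentre affected.

**Compound list**

1 | (R)-(−)-linalool | C=C[C@](C)(O)CCC=C(C)C | starting material
2 | (R)-1-methylcyclopent-2-en-1-ol | C1C[C@@](C)(O)C=C1 | intermediate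
3 | (R)-tert-butyldimethyl[(1-methylcyclopent-2-en-1-yl)oxy]silane | C1C[C@@](C)(O[Si](C)(C)C(C)(C)C)C=C1 | intermediate
4 | (1R,2R,5R)-6,6-dichloro-2-methyl-2-(tert-butyldimethylsilyloxy)bicyclo[3.2.0]heptan-7-one | ClC1(Cl)[C@@H]2CC[C@@](C)(O[Si](C)(C)C(C)(C)C)[C@@H]2C1=O | intermediate
5 | (1R,5R,6R)-2,2-dichloro-6-methyl-6-(tert-butyldimethylsilyloxy)bicyclo[3.3.0]octan-3-one | ClC1(Cl)[C@@H]2CC[C@@](C)(O[Si](C)(C)C(C)(C)C)[C@@H]2CC1=O | intermediate
6 | (1R,5R,6R)-6-(tert-butyldimethylsilyloxy)-2,2,6-trimethylbicyclo[3.3.0]octan-3-one (ring-fusion H cis to the silyloxy group) | CC1(C)[C@@H]2CC[C@@](C)(O[Si](C)(C)C(C)(C)C)[C@@H]2CC1=O | intermediate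
7 | (1R,5S,6R)-6-(tert-butyldimethylsilyloxy)-2,2,6-trimethyl-3-(trimethylsilyloxy)bicyclo[3.3.0]oct-3-ene | CC1(C)[C@@H]2CC[C@@](C)(O[Si](C)(C)C(C)(C)C)[C@@H]2C=C1O[Si](C)(C)C | intermediate
8 | dichlorocyclobutanone adduct of 7 (CCl2 on the siloxy carbon) | CC1(C)[C@@H]2CC[C@@](C)(O[Si](C)(C)C(C)(C)C)[C@@H]2C3C(=O)C(Cl)(Cl)C13O[Si](C)(C)C | intermediate
9 | dechlorinated siloxycyclobutanone | CC1(C)[C@@H]2CC[C@@](C)(O[Si](C)(C)C(C)(C)C)[C@@H]2C3C(=O)CC13O[Si](C)(C)C | intermediate (not isolated)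
10 | (1R,7R,8R)-8-(tert-butyldimethylsilyloxy)-2,2,8-trimethylbicyclo[5.3.0]decane-3,5-dione | CC1(C)[C@@H]2CC[C@@](C)(O[Si](C)(C)C(C)(C)C)[C@@H]2CC(=O)CC1=O | intermediate
11 | (1R,7R,8R)-8-(tert-butyldimethylsilyloxy)-2,2,4,8-tetramethylbicyclo[5.3.0]decane-3,5-dione | CC1(C)[C@@H]2CC[C@@](C)(O[Si](C)(C)C(C)(C)C)[C@@H]2CC(=O)C(C)C1=O | intermediate
12 | (1R,7R,8R)-8-(tert-butyldimethylsilyloxy)-5-methoxy-2,2,4,8-tetramethylbicyclo[5.3.0]dec-4-en-3-one | CC1(C)[C@@H]2CC[C@@](C)(O[Si](C)(C)C(C)(C)C)[C@@H]2CC(OC)=C(C)C1=O | intermediate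
13 | (S)-α-hydroxy-γ-butyrolactone | O[C@H]1CCOC1=O | starting material
14 | (3S)-4-methylpentane-1,3,4-triol | OCC[C@H](O)C(C)(C)O | intermediate
15 | 2-[(4S)-2,2,5,5-tetramethyl-1,3-dioxolan-4-yl]ethan-1-ol | OCC[C@@H]1OC(C)(C)OC1(C)C | intermediate
16 | (4S)-4-(2-iodoethyl)-2,2,5,5-tetramethyl-1,3-dioxolane | ICC[C@@H]1OC(C)(C)OC1(C)C | intermediate
17 | (S)-(+)-linalool | C=C[C@@](C)(O)CCC=C(C)C | starting material
18 | ozonide of 17 at the trisubstituted alkene | C=C[C@@](C)(O)CCC1OOC(C)(C)O1 | intermediate (not isolated)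
19 | (5S)-5-ethenyl-5-methyloxolan-2-ol | C=C[C@]1(C)CCC(O)O1 | intermediate
20 | (6S)-2,6-dimethylocta-1,7-diene-3,6-diol | C=C[C@@](C)(O)CCC(O)C(C)=C | intermediate
21 | (4S)-2,4-dimethylcyclohex-2-ene-1,4-diol | CC1=C[C@@](C)(O)CCC1O | intermediate
22 | (4S)-4-hydroxy-2,4-dimethylcyclohex-2-en-1-one | CC1=C[C@@](C)(O)CCC1=O | intermediate
23 | bis(bromomagnesium) enolate/alkoxide after vinyl addition | C=C[C@@H]1C(C)=C(O[Mg]Br)CC[C@]1(C)O[Mg]Br | intermediate (not isolated)
24 | (3R,4S)-3-ethenyl-2,4-dimethyl-1,4-bis(triethylsilyloxy)cyclohex-1-ene (vinyl cis to the C4 oxygen) | C=C[C@@H]1C(C)=C(O[Si](CC)(CC)CC)CC[C@]1(C)O[Si](CC)(CC)CC | intermediate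
25 | lithium enolate of the C1 ketone | C=C[C@@H]1C(C)=C(O[Li])CC[C@]1(C)O[Si](CC)(CC)CC | intermediate (not isolated)
26 | (2R,3R,4S)-3-ethenyl-2,4-dimethyl-2-{2-[(4S)-2,2,5,5-tetramethyl-1,3-dioxolan-4-yl]ethyl}-4-(triethylsilyloxy)cyclohexan-1-one | C=C[C@@H]1[C@@](C)(CC[C@@H]2OC(C)(C)OC2(C)C)C(=O)CC[C@]1(C)O[Si](CC)(CC)CC | intermediate
27 | tricyclic ketal (6,8-dioxabicyclo[3.2.1]octane fused to the cyclohexane) | C=C[C@@H]1[C@@]2(C)CC[C@@H]3O[C@@]2(CC[C@]1(C)O[Si](CC)(CC)CC)OC3(C)C | intermediate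
28 | (3S,5aR,6R,7S,9aR)-6-ethenyl-2,2,5a,7-tetramethyl-3,7-bis(triethylsilyloxy)decahydro-1-benzoxepine (trans-fused) | C=C[C@@H]1[C@@]2(C)CC[C@H](O[Si](CC)(CC)CC)C(C)(C)O[C@@H]2CC[C@]1(C)O[Si](CC)(CC)CC | intermediate
29 | alkylzirconocene chloride from 28 | Cl[Zr](CC[C@@H]1[C@@]2(C)CC[C@H](O[Si](CC)(CC)CC)C(C)(C)O[C@@H]2CC[C@]1(C)O[Si](CC)(CC)CC)(C3C=CC=C3)C4C=CC=C4 | intermediate (not isolated)
30 | (3S,5aR,6R,7S,9aR)-6-(2-iodoethyl)-2,2,5a,7-tetramethyl-3,7-bis(triethylsilyloxy)decahydro-1-benzoxepine | ICC[C@@H]1[C@@]2(C)CC[C@H](O[Si](CC)(CC)CC)C(C)(C)O[C@@H]2CC[C@]1(C)O[Si](CC)(CC)CC | intermediate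
31 | alkyllithium from 30 | [Li]CC[C@@H]1[C@@]2(C)CC[C@H](O[Si](CC)(CC)CC)C(C)(C)O[C@@H]2CC[C@]1(C)O[Si](CC)(CC)CC | intermediate (not isolated)
32 | lithium alkoxide of the 1,2-adduct of 31 to 12 | CC1(C)[C@@H]2CC[C@@](C)(O[Si](C)(C)C(C)(C)C)[C@@H]2CC(OC)=C(C)C1(O[Li])CC[C@@H]3[C@@]4(C)CC[C@H](O[Si](CC)(CC)CC)C(C)(C)O[C@@H]4CC[C@]3(C)O[Si](CC)(CC)CC | intermediate (not isolated)
33 | target CNP0397160.2 | CC1=C(CC[C@@H]2[C@@]3(C)CC[C@H](O)C(C)(C)O[C@@H]3CC[C@]2(C)O)C(C)(C)[C@@H]2CC[C@@](C)(O)[C@@H]2CC1=O | target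

**Step count and risks**

Total steps: 23 (hydroazulenone half 10, side-chain iodide 3, benzoxepane half 9, union 1). Longest linear sequence: 11 steps (steps 1–10, then step 23).

The three steps most likely to fail:

Step 3 (first dichloroketene cycloaddition). Facial selection between methyl and silyloxy on the same allylic carbon may be modest. Fallback: carry the diastereomer mixture through steps 4–6 to silyl enol ether 7 and remove the ring-fusion stereocentres. Saegusa–Ito dehydrogenation of 7 with Pd(OAc)2 in MeCN gives (6R)-6-(tert-butyldimethylsilyloxy)-2,2,6-trimethylbicyclo[3.3.0]oct-4-en-3-one F1. KOt-Bu in t-BuOH/THF followed by kinetic protonation with AcOH at −78 °C deconjugates it to (6R)-6-(tert-butyldimethylsilyloxy)-2,2,6-trimethylbicyclo[3.3.0]oct-1(5)-en-3-one F2. TBAF frees the alcohol (6R)-6-hydroxy-2,2,6-trimethylbicyclo[3.3.0]oct-1(5)-en-3-one F3. Hydroxyl-directed hydrogenation with [Ir(cod)(PCy3)(py)]PF6 and H2 in CH2Cl2 then delivers both ring-fusion hydrogens cis to the hydroxyl, giving (1R,5R,6R)-6-hydroxy-2,2,6-trimethylbicyclo[3.3.0]octan-3-one F4. TBSOTf/2,6-lutidine returns the route to 6. This corrects facial selectivity only, not a wrong regiochemistry of the cycloaddition.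

Step 19 (quaternary centre by alkylation with an unactivated iodide). Fallback from 24 and 15: form the bond by a Mukaiyama aldol reaction and then remove the extra oxygen. Dess–Martin oxidation of 15 gives 2-[(4S)-2,2,5,5-tetramethyl-1,3-dioxolan-4-yl]acetaldehyde F5. BF3·OEt2-mediated aldol addition of 24 to F5 at −78 °C, expected anti to the vinyl group, gives (2S,3R,4S)-3-ethenyl-2-{1-hydroxy-2-[(4S)-2,2,5,5-tetramethyl-1,3-dioxolan-4-yl]ethyl}-2,4-dimethyl-4-(triethylsilyloxy)cyclohexan-1-one F6. PhOC(S)Cl/pyridine converts it into the O-phenyl thionocarbonate of F6 F7, and Barton–McCombie deoxygenation (Bu3SnH, AIBN, toluene, 80 °C) returns the route to 26.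

Step 21 (regio- and stereoselective ketal opening). Fallback from 24: close the oxepane by Markovnikov iodoetherification instead. Alkylation of the lithium enolate from 24 with 5-iodo-2-methylpent-2-ene (as in step 19) gives (2R,3R,4S)-3-ethenyl-2,4-dimethyl-2-(4-methylpent-3-en-1-yl)-4-(triethylsilyloxy)cyclohexan-1-one F8. NaBH4 reduction (axial hydride, equatorial alcohol trans to the new chain) gives (1R,2R,3R,4S)-3-ethenyl-2,4-dimethyl-2-(4-methylpent-3-en-1-yl)-4-(triethylsilyloxy)cyclohexan-1-ol F9. N-Iodosuccinimide in CH2Cl2 effects the seven-membered ring closure onto the tertiary alkene carbon to give (5aR,6R,7S,9aR)-6-ethenyl-3-iodo-2,2,5a,7-tetramethyl-7-(triethylsilyloxy)decahydro-1-benzoxepine F10. Radical hydroxylation (Bu3SnH, air, toluene, then PPh3) gives (5aR,6R,7S,9aR)-6-ethenyl-2,2,5a,7-tetramethyl-7-(triethylsilyloxy)decahydro-1-benzoxepin-3-ol as C3 epimers F11. Dess–Martin oxidation gives (5aR,6R,7S,9aR)-6-ethenyl-2,2,5a,7-tetramethyl-7-(triethylsilyloxy)octahydro-1-benzoxepin-3(2H)-one F12. NaBH4 reduction, expected from the face opposite the angular methyl, gives (3S,5aR,6R,7S,9aR)-6-ethenyl-2,2,5a,7-tetramethyl-7-(triethylsilyloxy)decahydro-1-benzoxepin-3-ol F13, and TESOTf/2,6-lutidine returns the route to 28.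

**Further compounds**

F1 | step 3 | (6R)-6-(tert-butyldimethylsilyloxy)-2,2,6-trimethylbicyclo[3.3.0]oct-4-en-3-one | CC1(C)C2CC[C@@](C)(O[Si](C)(C)C(C)(C)C)C2=CC1=O
F2 | step 3 | (6R)-6-(tert-butyldimethylsilyloxy)-2,2,6-trimethylbicyclo[3.3.0]oct-1(5)-en-3-one | O=C1CC2=C(CC[C@@]2(C)O[Si](C)(C)C(C)(C)C)C1(C)C
F3 | step 3 | (6R)-6-hydroxy-2,2,6-trimethylbicyclo[3.3.0]oct-1(5)-en-3-one | O=C1CC2=C(CC[C@@]2(C)O)C1(C)C
F4 | step 3 | (1R,5R,6R)-6-hydroxy-2,2,6-trimethylbicyclo[3.3.0]octan-3-one | CC1(C)[C@@H]2CC[C@@](C)(O)[C@@H]2CC1=O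
F5 | step 19 | 2-[(4S)-2,2,5,5-tetramethyl-1,3-dioxolan-4-yl]acetaldehyde | O=CC[C@@H]1OC(C)(C)OC1(C)C
F6 | step 19 | (2S,3R,4S)-3-ethenyl-2-{1-hydroxy-2-[(4S)-2,2,5,5-tetramethyl-1,3-dioxolan-4-yl]ethyl}-2,4-dimethyl-4-(triethylsilyloxy)cyclohexan-1-one | C=C[C@@H]1[C@@](C)(C(O)C[C@@H]2OC(C)(C)OC2(C)C)C(=O)CC[C@]1(C)O[Si](CC)(CC)CC
F7 | step 19 | O-phenyl thionocarbonate of F6 | C=C[C@@H]1[C@@](C)(C(OC(=S)Oc2ccccc2)C[C@@H]3OC(C)(C)OC3(C)C)C(=O)CC[C@]1(C)O[Si](CC)(CC)CC
F8 | step 21 | (2R,3R,4S)-3-ethenyl-2,4-dimethyl-2-(4-methylpent-3-en-1-yl)-4-(triethylsilyloxy)cyclohexan-1-one | C=C[C@@H]1[C@@](C)(CCC=C(C)C)C(=O)CC[C@]1(C)O[Si](CC)(CC)CC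
F9 | step 21 | (1R,2R,3R,4S)-3-ethenyl-2,4-dimethyl-2-(4-methylpent-3-en-1-yl)-4-(triethylsilyloxy)cyclohexan-1-ol | C=C[C@@H]1[C@@](C)(CCC=C(C)C)[C@H](O)CC[C@]1(C)O[Si](CC)(CC)CC
F10 | step 21 | (5aR,6R,7S,9aR)-6-ethenyl-3-iodo-2,2,5a,7-tetramethyl-7-(triethylsilyloxy)decahydro-1-benzoxepine | C=C[C@@H]1[C@@]2(C)CCC(I)C(C)(C)O[C@@H]2CC[C@]1(C)O[Si](CC)(CC)CC
F11 | step 21 | (5aR,6R,7S,9aR)-6-ethenyl-2,2,5a,7-tetramethyl-7-(triethylsilyloxy)decahydro-1-benzoxepin-3-ol (C3 epimers) | C=C[C@@H]1[C@@]2(C)CCC(O)C(C)(C)O[C@@H]2CC[C@]1(C)O[Si](CC)(CC)CC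
F12 | step 21 | (5aR,6R,7S,9aR)-6-ethenyl-2,2,5a,7-tetramethyl-7-(triethylsilyloxy)octahydro-1-benzoxepin-3(2H)-one | C=C[C@@H]1[C@@]2(C)CCC(=O)C(C)(C)O[C@@H]2CC[C@]1(C)O[Si](CC)(CC)CC
F13 | step 21 | (3S,5aR,6R,7S,9aR)-6-ethenyl-2,2,5a,7-tetramethyl-7-(triethylsilyloxy)decahydro-1-benzoxepin-3-ol | C=C[C@@H]1[C@@]2(C)CC[C@H](O)C(C)(C)O[C@@H]2CC[C@]1(C)O[Si](CC)(CC)CC
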